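Ring A, the 2-methoxycyclopent-2-enone, is numbered C1(OMe)=C2(Ar)–C3(spiro)–C4(OMe)(Ar)–C5(=O), with the oxirane CH2 as C6. The route rests on cutting C5–C1 and C1=C2. C1 has the C5 carbonyl on one side and the aryl-substituted C2 on the other, so it is brought in as the carbanion of diethyl (methoxymethyl)phosphonate. In one flask this carbanion should be acylated by a C5 ester and then olefinate a C2 aryl ketone, closing ring A with both bonds. The precursor is an open-chain γ-keto ester, methyl 2-aryl-2-methoxy-2-(2-aroyloxiran-2-yl)acetate, that already holds the oxirane and both stereocentres: C4 from (S)-4-hydroxymandelic acid, C3 from a nucleophilic epoxidation.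

Key step: step 8

Remark: (S)-4-hydroxymandelic acid is assumed to be available enantiopure; both phenols are carried as triisopropylsilyl ethers, since aryl tert-butyldimethylsilyl ethers would be at risk from the hydroxide, peroxide and methoxide met in steps 6 to 8.

Step 1
Reactants: 1 (S)-4-hydroxymandelic acid
Product: 3 (2S)-2-hydroxy-2-[4-(triisopropylsilyloxy)phenyl]acetic acid, via silyl ester 2 (not isolated)
Conditions: i-Pr3SiCl (2.3 equiv), imidazole, DMF, 0 °C to rt; then 1 M aq. HCl, THF, rt
Reagents that add atoms: triisopropylsilyl chloride, CC(C)[Si](Cl)(C(C)C)C(C)C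
Why: O-silylation of the phenol and the carboxyl group (the hindered α-hydroxyl should be left) followed by mild hydrolysis of the labile silyl ester should give the phenol-protected acid with the stereocentre untouched.

Step 2
Reactants: 3 (2S)-2-hydroxy-2-[4-(triisopropylsilyloxy)phenyl]acetic acid; 4 pivalaldehyde
Product: 5 (2S,5S)-2-tert-butyl-5-[4-(triisopropylsilyloxy)phenyl]-1,3-dioxolan-4-one (cis)
Conditions: cat. TsOH·H2O, pentane, reflux, Dean–Stark; cis isomer purified by crystallisation
Reagents that add atoms: none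
Why: Acid-catalysed acetalisation under thermodynamic control should give the cis-dioxolanone needed for self-regeneration of the stereocentre, the new acetal centre (2S) being set by the preference of tert-butyl and aryl for the same face of the ring.

Step 3
Reactants: 6 2-bromo-4'-hydroxyacetophenone
Product: 7 2-bromo-1-[4-(triisopropylsilyloxy)phenyl]ethan-1-one
Conditions: i-Pr3SiOTf, 2,6-lutidine, CH2Cl2, −78 to 0 °C
Reagents that add atoms: triisopropylsilyl trifluoromethanesulfonate, CC(C)[Si](OS(=O)(=O)C(F)(F)F)(C(C)C)C(C)C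
Why: O-silylation of the phenol with a silyl triflate and a hindered, weakly nucleophilic base should avoid N-alkylation of the base and halide exchange at the α-bromo ketone.

Step 4
Reactants: 5 (2S,5S)-2-tert-butyl-5-[4-(triisopropylsilyloxy)phenyl]-1,3-dioxolan-4-one; 7 2-bromo-1-[4-(triisopropylsilyloxy)phenyl]ethan-1-one
Product: 9 (2S,5S)-2-tert-butyl-5-{2-oxo-2-[4-(triisopropylsilyloxy)phenyl]ethyl}-5-[4-(triisopropylsilyloxy)phenyl]-1,3-dioxolan-4-one, via lithium enolate 8 (not isolated)
Conditions: LiN(SiMe3)2 (1.05 equiv), THF, −78 °C; enolate added to 7 (1.3 equiv) in THF, −78 to −40 °C; AcOH quench at −78 °C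
Reagents that add atoms: none
Why: SN2 alkylation of the planar dioxolanone enolate by the activated primary bromide should occur on the face anti to tert-butyl, so the phenacyl carbon takes the place of the former C5 hydrogen and the quaternary centre forms with overall retention (self-regeneration of stereocentres), while the low temperature and cold quench spare the base-sensitive β-acyloxy ketone.

Step 5
Reactants: 9 (2S,5S)-2-tert-butyl-5-{2-oxo-2-[4-(triisopropylsilyloxy)phenyl]ethyl}-5-[4-(triisopropylsilyloxy)phenyl]-1,3-dioxolan-4-one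
Product: 10 (2S,5R)-2-tert-butyl-5-{3-oxo-3-[4-(triisopropylsilyloxy)phenyl]prop-1-en-2-yl}-5-[4-(triisopropylsilyloxy)phenyl]-1,3-dioxolan-4-one
Conditions: (CH2O)n, N-methylanilinium trifluoroacetate, THF, reflux
Reagents that add atoms: paraformaldehyde (formaldehyde), C=O
Why: Mannich-type α-methylenation of the aryl ketone (enol addition to the iminium ion, then β-elimination of the amine) runs under weakly acidic conditions, which avoids enolate formation next to the acetal oxygen and removes the last enolisable hydrogen before any base is used; no stereocentre is touched.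

Step 6
Reactants: 10 (2S,5R)-2-tert-butyl-5-{3-oxo-3-[4-(triisopropylsilyloxy)phenyl]prop-1-en-2-yl}-5-[4-(triisopropylsilyloxy)phenyl]-1,3-dioxolan-4-one
Product: 11 (2S,5R)-2-tert-butyl-5-{(2R)-2-[4-(triisopropylsilyloxy)benzoyl]oxiran-2-yl}-5-[4-(triisopropylsilyloxy)phenyl]-1,3-dioxolan-4-one
Conditions: t-BuOOH (anhydrous, decane), n-BuLi, THF, −78 °C; then 10, −78 to −20 °C; aq. NH4Cl
Reagents that add atoms: tert-butyl hydroperoxide, CC(C)(C)OO
Why: Weitz–Scheffer nucleophilic epoxidation (conjugate addition of lithium tert-butyl peroxide to the aryl vinyl ketone, then 3-exo-tet closure of the lithium enolate onto the O–O bond) sets C3 in the closure, which should occur anti to the bulky aryl group on the dioxolanone with the ring oxygen O1 inside and lithium-bridged to the enolate oxygen, giving the (R)-oxirane.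

Step 7
Reactants: 11 (2S,5R)-2-tert-butyl-5-{(2R)-2-[4-(triisopropylsilyloxy)benzoyl]oxiran-2-yl}-5-[4-(triisopropylsilyloxy)phenyl]-1,3-dioxolan-4-one
Product: 13 methyl (2R)-2-methoxy-2-[4-(triisopropylsilyloxy)phenyl]-2-{(2R)-2-[4-(triisopropylsilyloxy)benzoyl]oxiran-2-yl}acetate, via lithium carboxylate 12 (not isolated)
Conditions: LiOH·H2O (1.5 equiv), THF/H2O, 0 °C; evaporate, toluene azeotrope; then NaH, MeI, DMF, 0 °C to rt
Reagents that add atoms: lithium hydroxide, [Li+].[OH-]; iodomethane, CI
Why: Saponification of the activated acetal lactone releases pivalaldehyde without acidification (the β,γ-epoxy acid is never free), and carboxylate alkylation plus Williamson etherification with iodomethane should give the open-chain methyl ester methyl ether; C3 is already quaternary, so neither retro-aldol cleavage nor β-elimination is possible and both stereocentres are kept.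

Step 8
Reactants: 13 methyl (2R)-2-methoxy-2-[4-(triisopropylsilyloxy)phenyl]-2-{(2R)-2-[4-(triisopropylsilyloxy)benzoyl]oxiran-2-yl}acetate; 14 diethyl (methoxymethyl)phosphonate
Product: 17 (3R,4R)-4,6-dimethoxy-4,7-bis[4-(triisopropylsilyloxy)phenyl]-1-oxaspiro[2.4]hept-6-en-5-one, via lithiated phosphonate 15 (not isolated), via keto phosphonate 16 (not isolated)
Conditions: 14 (2.5 equiv), LiN(iPr)2 (2.5 equiv), THF, −78 °C; then 13, −78 to 0 °C; then rt (to 40 °C); aq. NH4Cl
Reagents that add atoms: none
Why: The α-lithio phosphonate 15 adds to the ester carbonyl C5 and methoxide is expelled, and the β-keto phosphonate 16 is deprotonated at once by a second equivalent of 15; on warming, its stabilised carbanion C1 attacks the C2 ketone and syn elimination of lithium diethyl phosphate from the oxaphosphetane leaves the C1=C2 double bond. The closest known reaction types are the Claisen-type acylation of α-lithio phosphonates by esters and the intramolecular Horner–Wadsworth–Emmons closure of 1,4-dicarbonyl-derived β-keto phosphonates (or of enol lactones in one flask) to cyclopentenones. Ring A closes by 5-exo-trig attack of C1 on the C2 carbonyl, the mode common to cyclopentenone-forming intramolecular olefinations and aldol condensations. No stereocentre is formed, and C3 and C4, both quaternary and without acidic hydrogen, are carried through. The step needs reaction of 15 at the ester before the ketone: the ester is activated by its α-methoxy group (inductively and through lithium chelation), while the ketone is non-enolisable, flanked by the quaternary C3 and deactivated by the para-silyloxy group, and an adduct of unstabilised 15 with it cannot eliminate and should revert on warming, leaving the enolate of 16 as the sink. The triisopropylsilyl ethers and the oxirane should tolerate the lithium methoxide released.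

Step 9
Reactants: 17 (3R,4R)-4,6-dimethoxy-4,7-bis[4-(triisopropylsilyloxy)phenyl]-1-oxaspiro[2.4]hept-6-en-5-one
Product: 18 (3R,4R)-4,7-bis(4-hydroxyphenyl)-4,6-dimethoxy-1-oxaspiro[2.4]hept-6-en-5-one (CNP0504072.1)
Conditions: Bu4NF, AcOH (1:1), THF, 0 °C
Reagents that add atoms: none
Why: Fluoride-induced desilylation cleaves both aryl silyl ethers, and buffering with acetic acid should keep the released phenoxides from opening the oxirane or adding to the enone.

Compound list
1 | (S)-4-hydroxymandelic acid | O[C@@H](c1ccc(O)cc1)C(=O)O | starting material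
2 | triisopropylsilyl (2S)-2-hydroxy-2-[4-(triisopropylsilyloxy)phenyl]acetate | O[C@@H](c1ccc(O[Si](C(C)C)(C(C)C)C(C)C)cc1)C(=O)O[Si](C(C)C)(C(C)C)C(C)C | intermediate
3 | (2S)-2-hydroxy-2-[4-(triisopropylsilyloxy)phenyl]acetic acid | O[C@@H](c1ccc(O[Si](C(C)C)(C(C)C)C(C)C)cc1)C(=O)O | intermediate
4 | pivalaldehyde | CC(C)(C)C=O | starting material
5 | (2S,5S)-2-tert-butyl-5-[4-(triisopropylsilyloxy)phenyl]-1,3-dioxolan-4-one | CC(C)(C)[C@H]1O[C@@H](c2ccc(O[Si](C(C)C)(C(C)C)C(C)C)cc2)C(=O)O1 | intermediate
6 | 2-bromo-4'-hydroxyacetophenone | O=C(CBr)c1ccc(O)cc1 | starting material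
7 | 2-bromo-1-[4-(triisopropylsilyloxy)phenyl]ethan-1-one | O=C(CBr)c1ccc(O[Si](C(C)C)(C(C)C)C(C)C)cc1 | intermediate
8 | lithium (2S)-2-tert-butyl-5-[4-(triisopropylsilyloxy)phenyl]-1,3-dioxol-4-olate | [Li+].[O-]C1=C(c2ccc(O[Si](C(C)C)(C(C)C)C(C)C)cc2)O[C@H](C(C)(C)C)O1 | intermediate
9 | (2S,5S)-2-tert-butyl-5-{2-oxo-2-[4-(triisopropylsilyloxy)phenyl]ethyl}-5-[4-(triisopropylsilyloxy)phenyl]-1,3-dioxolan-4-one | CC(C)(C)[C@H]1O[C@@](CC(=O)c2ccc(O[Si](C(C)C)(C(C)C)C(C)C)cc2)(c2ccc(O[Si](C(C)C)(C(C)C)C(C)C)cc2)C(=O)O1 | intermediate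
10 | (2S,5R)-2-tert-butyl-5-{3-oxo-3-[4-(triisopropylsilyloxy)phenyl]prop-1-en-2-yl}-5-[4-(triisopropylsilyloxy)phenyl]-1,3-dioxolan-4-one | CC(C)(C)[C@H]1O[C@@](C(=C)C(=O)c2ccc(O[Si](C(C)C)(C(C)C)C(C)C)cc2)(c2ccc(O[Si](C(C)C)(C(C)C)C(C)C)cc2)C(=O)O1 | intermediate
11 | (2S,5R)-2-tert-butyl-5-{(2R)-2-[4-(triisopropylsilyloxy)benzoyl]oxiran-2-yl}-5-[4-(triisopropylsilyloxy)phenyl]-1,3-dioxolan-4-one | CC(C)(C)[C@H]1O[C@@]([C@]2(CO2)C(=O)c2ccc(O[Si](C(C)C)(C(C)C)C(C)C)cc2)(c2ccc(O[Si](C(C)C)(C(C)C)C(C)C)cc2)C(=O)O1 | intermediate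
12 | lithium (2R)-2-hydroxy-2-[4-(triisopropylsilyloxy)phenyl]-2-{(2R)-2-[4-(triisopropylsilyloxy)benzoyl]oxiran-2-yl}acetate | [Li+].[O-]C(=O)[C@@](O)(c1ccc(O[Si](C(C)C)(C(C)C)C(C)C)cc1)[C@]1(CO1)C(=O)c1ccc(O[Si](C(C)C)(C(C)C)C(C)C)cc1 | intermediate
13 | methyl (2R)-2-methoxy-2-[4-(triisopropylsilyloxy)phenyl]-2-{(2R)-2-[4-(triisopropylsilyloxy)benzoyl]oxiran-2-yl}acetate | COC(=O)[C@@](OC)(c1ccc(O[Si](C(C)C)(C(C)C)C(C)C)cc1)[C@]1(CO1)C(=O)c1ccc(O[Si](C(C)C)(C(C)C)C(C)C)cc1 | intermediate
14 | diethyl (methoxymethyl)phosphonate | CCOP(=O)(COC)OCC | starting material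
15 | lithium salt of diethyl (methoxymethyl)phosphonate, lithiated at the P–CH carbon | [Li+].CCOP(=O)([CH-]OC)OCC | intermediate
16 | diethyl {(3R)-1,3-dimethoxy-2-oxo-3-[4-(triisopropylsilyloxy)phenyl]-3-{(2R)-2-[4-(triisopropylsilyloxy)benzoyl]oxiran-2-yl}propyl}phosphonate (both C1 epimers) | CCOP(=O)(OCC)C(OC)C(=O)[C@@](OC)(c1ccc(O[Si](C(C)C)(C(C)C)C(C)C)cc1)[C@]1(CO1)C(=O)c1ccc(O[Si](C(C)C)(C(C)C)C(C)C)cc1 | intermediate
17 | (3R,4R)-4,6-dimethoxy-4,7-bis[4-(triisopropylsilyloxy)phenyl]-1-oxaspiro[2.4]hept-6-en-5-one | COC1=C(c2ccc(O[Si](C(C)C)(C(C)C)C(C)C)cc2)[C@@]2(CO2)[C@](OC)(c2ccc(O[Si](C(C)C)(C(C)C)C(C)C)cc2)C1=O | intermediate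
18 | (3R,4R)-4,7-bis(4-hydroxyphenyl)-4,6-dimethoxy-1-oxaspiro[2.4]hept-6-en-5-one | COC1=C(c2ccc(O)cc2)[C@@]2(CO2)[C@](OC)(c2ccc(O)cc2)C1=O | target

Total steps: 9. Longest linear sequence: 8 steps (1, 2, 4, 5, 6, 7, 8, 9).

Steps most likely to fail

Step 8. The lithiated phosphonate may add to the C2 ketone faster than to the hindered ester, and the alkoxide so formed may lactonise onto the ester and trap the wrong adduct. Ring closure of the lithium enolate may also be slow. The fallback masks the ketone and runs the two bond formations separately with known reactions. It sets out from 13: NaBH4 (MeOH, 0 °C) reduces the C2 ketone, and the alcohol closes onto the ester (cat. DBU if needed) to give the spiro-epoxy γ-lactone F1, in which the acyl group is a tied-back lactone and no ketone is present. Lithiated 14 (2.2 equiv, THF, −78 °C) opens the lactone to the hydroxy keto phosphonate F2, which is in equilibrium with its lactol. Dess–Martin oxidation restores the C2 ketone and gives 16, now isolated. K2CO3 with 18-crown-6 in toluene (or LiCl and DBU in MeCN) then closes ring A, and the route is rejoined at 17.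

Step 6. Facial selectivity in the ring closure of the peroxy enolate may be poor, because the lactone carbonyl and not the ring oxygen may take the inside position. The fallback changes the order of events so that the oxirane is closed on an open-chain ester whose free methoxy group can chelate lithium. It sets out from 9: LiOH/H2O2 (THF/H2O, 0 °C) cleaves the acetal to the hydroxy acid F3. MeOTf with 2,6-di-tert-butyl-4-methylpyridine (CH2Cl2) methylates the acid and the tertiary alcohol without an alkoxide and gives the methoxy ester F4. The Mannich-type methylenation used in step 5 gives the enone ester F5. Lithium tert-butyl peroxide (THF, −78 to −20 °C) then closes the oxirane within a six-membered lithium chelate between the enolate oxygen and the C4 methoxy group, anti to aryl, and the route is rejoined at 13.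

Step 4. The enolate may attack the carbonyl group of the α-bromo ketone (epoxide formation), and the product may suffer base-induced β-elimination of the acetal oxygen. The fallback uses an electrophile without a carbonyl group and unmasks the ketone afterwards. It sets out from 7 (and 5): Me3SiCH2MgCl (THF, −78 °C) adds to the ketone of 7 to give the β-silyl carbinol F6, and acid-promoted Peterson olefination (cat. TsOH, CH2Cl2) gives the allylic bromide F7. Enolate 8, made from 5 as in step 4, is alkylated by it with the same facial sense to give the allylated dioxolanone F8. Ozonolysis (O3, CH2Cl2, −78 °C; Me2S) then gives the aryl ketone under neutral conditions, and the route is rejoined at 9.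

Further compounds
F1 | step 8 | (3S,7R)-7-methoxy-4,7-bis[4-(triisopropylsilyloxy)phenyl]-1,5-dioxaspiro[2.4]heptan-6-one (both C4 epimers) | O=C1OC(c2ccc(O[Si](C(C)C)(C(C)C)C(C)C)cc2)[C@@]2(CO2)[C@]1(OC)c1ccc(O[Si](C(C)C)(C(C)C)C(C)C)cc1
F2 | step 8 | diethyl {1,3-dimethoxy-2-oxo-3-[4-(triisopropylsilyloxy)phenyl]-3-{2-[hydroxy(4-(triisopropylsilyloxy)phenyl)methyl]oxiran-2-yl}propyl}phosphonate, quaternary centres as in 13, epimers at C1 and at the carbinol carbon | CCOP(=O)(OCC)C(OC)C(=O)[C@@](OC)(c1ccc(O[Si](C(C)C)(C(C)C)C(C)C)cc1)[C@]1(CO1)C(O)c1ccc(O[Si](C(C)C)(C(C)C)C(C)C)cc1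
F3 | step 6 | (2S)-2-hydroxy-4-oxo-2,4-bis[4-(triisopropylsilyloxy)phenyl]butanoic acid | OC(=O)[C@@](O)(c1ccc(O[Si](C(C)C)(C(C)C)C(C)C)cc1)CC(=O)c1ccc(O[Si](C(C)C)(C(C)C)C(C)C)cc1
F4 | step 6 | methyl (2S)-2-methoxy-4-oxo-2,4-bis[4-(triisopropylsilyloxy)phenyl]butanoate | COC(=O)[C@@](OC)(c1ccc(O[Si](C(C)C)(C(C)C)C(C)C)cc1)CC(=O)c1ccc(O[Si](C(C)C)(C(C)C)C(C)C)cc1
F5 | step 6 | methyl (2R)-2-methoxy-3-methylidene-4-oxo-2,4-bis[4-(triisopropylsilyloxy)phenyl]butanoate | COC(=O)[C@@](OC)(c1ccc(O[Si](C(C)C)(C(C)C)C(C)C)cc1)C(=C)C(=O)c1ccc(O[Si](C(C)C)(C(C)C)C(C)C)cc1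
F6 | step 4 | 1-bromo-2-[4-(triisopropylsilyloxy)phenyl]-3-(trimethylsilyl)propan-2-ol (racemic) | OC(CBr)(C[Si](C)(C)C)c1ccc(O[Si](C(C)C)(C(C)C)C(C)C)cc1
F7 | step 4 | [4-(3-bromoprop-1-en-2-yl)phenoxy]triisopropylsilane | C=C(CBr)c1ccc(O[Si](C(C)C)(C(C)C)C(C)C)cc1
F8 | step 4 | (2S,5S)-2-tert-butyl-5-{2-[4-(triisopropylsilyloxy)phenyl]prop-2-en-1-yl}-5-[4-(triisopropylsilyloxy)phenyl]-1,3-dioxolan-4-one | CC(C)(C)[C@H]1O[C@@](CC(=C)c2ccc(O[Si](C(C)C)(C(C)C)C(C)C)cc2)(c2ccc(O[Si](C(C)C)(C(C)C)C(C)C)cc2)C(=O)O1
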